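**A direct plan and its weak points**

A direct plan would buy both arenes: 5-heptylresorcinol A1 would be acetylated by a Hoesch reaction and benzylated to ketone A2.
The perbenzylated ring C toluate A3 would be carboxylated at its benzylic position to the homophthalic half ester A4.
A crossed Claisen condensation of the enolate of A2 with the imidazolide of A4 would give diketone A5; hydrogenolysis would free the racemic hemiketal acid A6, and chiral HPLC would give the (R)-enantiomer.
Weakest steps:
- The final chromatographic resolution of A6: C2 would form without control, so half of the material would be the wrong enantiomer on every pass.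
- The Claisen union to A5: it would spend three equivalents of A2, a ketone that is itself two steps old, to buffer an enolisable acyl donor.
- The run-up from A1 to A2: a Hoesch acylation with a regiochemical leak, then benzyl groups that are put on only to be removed, all for a simple acetophenone.

**Retrosynthetic overview of the new route**

Ring A (C4a, C5 to C8, C8a) is not bought. It is cut across C4a–C8a and C5–C6, back to an acyclic alkynyl 1,3-diketone (ynone C4a≡C5 carrying the heptyl chain) and 1-methoxy-1,3-bis(trimethylsilyloxy)buta-1,3-diene; ring B is cut at O1–C2.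
Ring order: ring C is carried from orsellinic acid; ring A closes by Diels–Alder benzannulation, and the C8a–OH it unveils closes ring B on the C2 ketone in the same flask.
The C2–C3 bond is still made by a Claisen condensation, but its ketone partner is now a one-step ynone: no Hoesch reaction, no ring A protection, no advanced fragment in excess.
The labile C2 hemiketal beside the CO2H group is funnelled to (R) by crystallisation of an amine salt under equilibration through the open diketone, not resolved.

Key step: step 6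

Assumption: the C2 hemiketal equilibrates through the open diketone in the presence of amine base and holds its configuration in cold, weakly acidic medium; the enantiomer of 1-phenylethylamine whose less soluble salt is that of the (2R)-acid is to be established by a screen.

**Route**

Step 1
Reactants: 1 orsellinic acid (2,4-dihydroxy-6-methylbenzoic acid)
Product: 2 benzyl 2,4-bis(benzyloxy)-6-methylbenzoate
Conditions: BnBr (3.5 equiv), K2CO3, DMF, rt → 60 °C
Reagents that add atoms: benzyl bromide BrCc1ccccc1
Why: SN2 alkylation of the carboxylate followed by Williamson etherification of both phenols should give the perbenzylated toluate; no stereocentre is formed.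

Step 2
Reactants: 2 benzyl 2,4-bis(benzyloxy)-6-methylbenzoate
Product: 4 [3,5-bis(benzyloxy)-2-(benzyloxycarbonyl)phenyl]acetic acid, via benzylic lithium species 3 (not isolated)
Conditions: LiN(i-Pr)2 (1.2 equiv), THF, −78 °C; CO2 (g), −78 °C → rt; aq. HCl
Reagents that add atoms: carbon dioxide O=C=O
Why: Lateral lithiation of the ortho-toluate gives an ester-stabilised benzylic anion, and its carboxylation should give the homophthalic half ester.

Step 3
Reactants: 5 non-1-yne
Product: 7 undec-3-yn-2-one, via lithium non-1-yn-1-ide 6 (not isolated)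
Conditions: n-BuLi (1.05 equiv), THF, −78 °C; N-methoxy-N-methylacetamide, −78 → 0 °C; aq. HCl (1 M), 0 °C
Reagents that add atoms: N-methoxy-N-methylacetamide CC(=O)N(C)OC
Why: Acylation of a lithium acetylide by a Weinreb amide should stop at the ketone because the chelated tetrahedral adduct collapses only on work-up.

Step 4
Reactants: 4 [3,5-bis(benzyloxy)-2-(benzyloxycarbonyl)phenyl]acetic acid; 7 undec-3-yn-2-one
Product: 10 benzyl 2,4-bis(benzyloxy)-6-(2,4-dioxotridec-5-yn-1-yl)benzoate, via acyl imidazolide 8 (not isolated), via lithium enolate 9 (not isolated)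
Conditions: 4, 1,1'-carbonyldiimidazole (1.05 equiv), THF, rt, 1 h; 7 (3 equiv), LiN(SiMe3)2 (3 equiv), THF, −78 °C; imidazolide solution added, −78 → −30 °C; AcOH, −78 °C
Reagents that add atoms: none
Why: Crossed Claisen condensation of the kinetic methyl-ketone enolate with the acyl imidazolide should give the alkynyl 1,3-diketone; the surplus of the cheap enolate takes up the acidic protons, and the cold acetic acid quench keeps the product from closing to a 4-pyranone.

Step 5
Reactants: 11 methyl 3-(trimethylsilyloxy)but-2-enoate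
Product: 13 1-methoxy-1,3-bis(trimethylsilyloxy)buta-1,3-diene, via lithium dienolate 12 (not isolated)
Conditions: LiN(i-Pr)2 (1.1 equiv), THF, −78 °C; Me3SiCl, −78 °C → rt; filtration under argon, distillation
Reagents that add atoms: chlorotrimethylsilane C[Si](C)(C)Cl
Why: γ-Deprotonation of the silyl enol ether ester gives the extended dienolate, and its O-silylation should give the ketene-acetal diene.

Step 6
Reactants: 10 benzyl 2,4-bis(benzyloxy)-6-(2,4-dioxotridec-5-yn-1-yl)benzoate; 13 1-methoxy-1,3-bis(trimethylsilyloxy)buta-1,3-diene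
Product: 18 rac-benzyl 2,4-bis(benzyloxy)-6-[(5-heptyl-2,7-dihydroxy-4-oxo-3,4-dihydro-2H-chromen-2-yl)methyl]benzoate, via silyl enol ether 14 (not isolated), via cycloadduct 15 (not isolated), via tris(silyl) ether 16 (not isolated), via open-chain diketone 17 (not isolated)
Conditions: 13 (3.5 equiv), PhMe, 110 °C, sealed tube, 16 h; then THF/aq. citric acid (0.5 M), 0 °C → rt
Reagents that add atoms: none
Why: A thermal Diels–Alder reaction of the electron-rich ketene-acetal diene with the ynone (the first equivalent of 13 having silylated the enolised diketone to 14), followed by 1,4-elimination of methanol from cycloadduct 15, should build benzene ring A; the closest known reaction type is the benzannulation of 1-alkoxy-1,3-bis(silyloxy)butadienes with acetylenic esters or ketones to resorcylates or acylresorcinols. Ring A closes by the [4+2] cycloaddition (new bonds C4a–C8a and C5–C6), and ring B closes by 6-exo-trig addition of the unveiled C8a–OH to the C2 ketone of 17 during the mild aqueous desilylation (new bond O1–C2). The regiochemistry the target needs (acyl group flanked by OH and heptyl, second OH para to the acyl group) follows from the polarisation of both partners: the nucleophilic CH2 terminus of the diene bonds to the heptyl-bearing β-carbon of the ynone, and the ketene-acetal carbon to the α-carbon. The new stereocentre C2 forms without control, as the racemate, which the design accepts because C2 is equilibrated in step 7. The selectivity the step must secure is cycloaddition before 6-endo closure of the enol oxygen onto the ynone (4-pyranone formation), which the in situ O-silylation blocks; the benzyl ester, the benzyl ethers and the ketone carbonyls are not dienophiles under these conditions. The weakly acidic work-up is chosen to avoid dehydration of the hemiketal to the chromone.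

Step 7
Reactants: 18 rac-benzyl 2,4-bis(benzyloxy)-6-[(5-heptyl-2,7-dihydroxy-4-oxo-3,4-dihydro-2H-chromen-2-yl)methyl]benzoate; 19 1-phenylethylamine (enantiomer chosen to crystallise with the (2R)-acid)
Product: 21 1-phenylethan-1-aminium 2-{[(2R)-5-heptyl-2,7-dihydroxy-4-oxo-3,4-dihydro-2H-chromen-2-yl]methyl}-4,6-dihydroxybenzoate, via racemic acid 20 (not isolated)
Conditions: H2 (1 atm), 10% Pd/C, EtOAc/THF, rt; filtration; 19 (1.05 equiv), EtOAc/EtOH, 40 → 5 °C, seeding, slurry 48 h; filtration
Reagents that add atoms: none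
Why: Proposed new method: after the known neutral hydrogenolysis of the three benzyl groups over Pd/C, the racemic acid forms two diastereomeric salts with the amine that interconvert in solution, because the slight excess of amine catalyses ring opening of the C2 hemiketal to the achiral diketone and reclosure, so continuous crystallisation of the less soluble salt of the (2R)-acid should drain the equilibrium and set C2 (crystallisation-induced diastereomer transformation); the closest known reaction types are the second-order asymmetric transformation of base-epimerisable carboxylic acids as alkaloid or 1-phenylethylammonium salts and the crystallisation of a single anomer from a mutarotating hemiacetal.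

Step 8
Reactants: 21 1-phenylethan-1-aminium 2-{[(2R)-5-heptyl-2,7-dihydroxy-4-oxo-3,4-dihydro-2H-chromen-2-yl]methyl}-4,6-dihydroxybenzoate
Product: 22 2-{[(2R)-5-heptyl-2,7-dihydroxy-4-oxo-3,4-dihydro-2H-chromen-2-yl]methyl}-4,6-dihydroxybenzoic acid
Conditions: EtOAc / aq. citric acid (0.5 M), 0–5 °C; Na2SO4; evaporation below 25 °C
Reagents that add atoms: none
Why: Proton transfer to the carboxylate in a cold two-phase system (salt break) should free the acid without exposing C2 to base, so the configuration fixed in the crystal is kept.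

**Compound list**

1 | orsellinic acid (2,4-dihydroxy-6-methylbenzoic acid), achiral | Cc1cc(O)cc(O)c1C(=O)O | starting material
2 | benzyl 2,4-bis(benzyloxy)-6-methylbenzoate, achiral | Cc1cc(OCc2ccccc2)cc(OCc2ccccc2)c1C(=O)OCc1ccccc1 | intermediate
3 | benzyl 2,4-bis(benzyloxy)-6-(lithiomethyl)benzoate, achiral | [Li]Cc1cc(OCc2ccccc2)cc(OCc2ccccc2)c1C(=O)OCc1ccccc1 | intermediate (not isolated)
4 | [3,5-bis(benzyloxy)-2-(benzyloxycarbonyl)phenyl]acetic acid, achiral | OC(=O)Cc1cc(OCc2ccccc2)cc(OCc2ccccc2)c1C(=O)OCc1ccccc1 | intermediate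
5 | non-1-yne, achiral | C#CCCCCCCC | starting material
6 | lithium non-1-yn-1-ide, achiral | [Li]C#CCCCCCCC | intermediate (not isolated)
7 | undec-3-yn-2-one, achiral | CC(=O)C#CCCCCCCC | intermediate
8 | benzyl 2,4-bis(benzyloxy)-6-[2-(1H-imidazol-1-yl)-2-oxoethyl]benzoate, achiral | O=C(Cc1cc(OCc2ccccc2)cc(OCc2ccccc2)c1C(=O)OCc1ccccc1)n1ccnc1 | intermediate (not isolated)
9 | lithium undec-1-en-3-yn-2-olate, achiral | [Li]OC(=C)C#CCCCCCCC | intermediate (not isolated)
10 | benzyl 2,4-bis(benzyloxy)-6-(2,4-dioxotridec-5-yn-1-yl)benzoate, achiral | CCCCCCCC#CC(=O)CC(=O)Cc1cc(OCc2ccccc2)cc(OCc2ccccc2)c1C(=O)OCc1ccccc1 | intermediate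
11 | methyl 3-(trimethylsilyloxy)but-2-enoate, achiral | COC(=O)C=C(C)O[Si](C)(C)C | starting material
12 | lithium 1-methoxy-3-(trimethylsilyloxy)buta-1,3-dien-1-olate, achiral | [Li]OC(OC)=CC(=C)O[Si](C)(C)C | intermediate (not isolated)
13 | 1-methoxy-1,3-bis(trimethylsilyloxy)buta-1,3-diene, achiral | COC(O[Si](C)(C)C)=CC(=C)O[Si](C)(C)C | intermediate
14 | benzyl 2,4-bis(benzyloxy)-6-[4-oxo-2-(trimethylsilyloxy)tridec-2-en-5-yn-1-yl]benzoate, achiral | CCCCCCCC#CC(=O)C=C(O[Si](C)(C)C)Cc1cc(OCc2ccccc2)cc(OCc2ccccc2)c1C(=O)OCc1ccccc1 | intermediate (not isolated)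
15 | benzyl 2,4-bis(benzyloxy)-6-{4-[2-heptyl-6-methoxy-4,6-bis(trimethylsilyloxy)cyclohexa-1,4-dien-1-yl]-4-oxo-2-(trimethylsilyloxy)but-2-en-1-yl}benzoate, racemic | CCCCCCCC1=C(C(=O)C=C(O[Si](C)(C)C)Cc2cc(OCc3ccccc3)cc(OCc3ccccc3)c2C(=O)OCc2ccccc2)C(OC)(O[Si](C)(C)C)C=C(O[Si](C)(C)C)C1 | intermediate (not isolated)
16 | benzyl 2,4-bis(benzyloxy)-6-{4-[2-heptyl-4,6-bis(trimethylsilyloxy)phenyl]-4-oxo-2-(trimethylsilyloxy)but-2-en-1-yl}benzoate, achiral | CCCCCCCc1cc(O[Si](C)(C)C)cc(O[Si](C)(C)C)c1C(=O)C=C(O[Si](C)(C)C)Cc1cc(OCc2ccccc2)cc(OCc2ccccc2)c1C(=O)OCc1ccccc1 | intermediate (not isolated)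
17 | benzyl 2,4-bis(benzyloxy)-6-[4-(2,4-dihydroxy-6-heptylphenyl)-2,4-dioxobutyl]benzoate, achiral | CCCCCCCc1cc(O)cc(O)c1C(=O)CC(=O)Cc1cc(OCc2ccccc2)cc(OCc2ccccc2)c1C(=O)OCc1ccccc1 | intermediate (not isolated)
18 | rac-benzyl 2,4-bis(benzyloxy)-6-[(5-heptyl-2,7-dihydroxy-4-oxo-3,4-dihydro-2H-chromen-2-yl)methyl]benzoate, racemic at C2 | CCCCCCCc1cc(O)cc2c1C(=O)CC(O)(Cc1cc(OCc3ccccc3)cc(OCc3ccccc3)c1C(=O)OCc1ccccc1)O2 | intermediate
19 | 1-phenylethylamine, one enantiomer (configuration of the amine not encoded in the SMILES of 19 and 21) | CC(N)c1ccccc1 | starting material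
20 | rac-2-[(5-heptyl-2,7-dihydroxy-4-oxo-3,4-dihydro-2H-chromen-2-yl)methyl]-4,6-dihydroxybenzoic acid, racemic at C2 | CCCCCCCc1cc(O)cc2c1C(=O)CC(O)(Cc1cc(O)cc(O)c1C(=O)O)O2 | intermediate (not isolated)
21 | 1-phenylethan-1-aminium 2-{[(2R)-5-heptyl-2,7-dihydroxy-4-oxo-3,4-dihydro-2H-chromen-2-yl]methyl}-4,6-dihydroxybenzoate | CCCCCCCc1cc(O)cc2c1C(=O)C[C@@](O)(Cc1cc(O)cc(O)c1C(=O)[O-])O2.CC([NH3+])c1ccccc1 | intermediate
22 | 2-{[(2R)-5-heptyl-2,7-dihydroxy-4-oxo-3,4-dihydro-2H-chromen-2-yl]methyl}-4,6-dihydroxybenzoic acid | CCCCCCCc1cc(O)cc2c1C(=O)C[C@@](O)(Cc1cc(O)cc(O)c1C(=O)O)O2 | target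

**Step count and risks**

Total step count: 8. Longest linear sequence: 6 (steps 1, 2, 4, 6, 7, 8). Steps 3 and 5 are one-step preparations of the ynone and the diene.

Steps most likely to fail:

1. Step 7. The two diastereomeric salts may not differ enough in solubility, or equilibration through the open diketone may be slower than dehydration of the hemiketal to the chromone in the warm slurry. The fallback sets out from racemic acid 20, isolated by evaporation after the hydrogenolysis, and comes back at 22. It is a preparative HPLC separation on silica-bound amylose tris(3,5-dimethylphenylcarbamate) (hexane/i-PrOH/HCO2H, 5 °C). The unwanted 2-{[(2S)-5-heptyl-2,7-dihydroxy-4-oxo-3,4-dihydro-2H-chromen-2-yl]methyl}-4,6-dihydroxybenzoic acid F1 would be re-equilibrated with a trace of Et3N and re-injected.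

2. Step 6. The enolised alkynyl diketone may close thermally to a 4-pyranone before it is silylated, or the silylated ynone may be too weak a dienophile, so the cycloaddition stalls. The fallback sets out from ynone 7, diene 13 and acid 4 and comes back at 18; it makes ring A first on the simple ynone, which carries no acidic enol. Cycloaddition of 7 with 13 (PhMe, 110 °C; aq. citric acid) would give 1-(2,4-dihydroxy-6-heptylphenyl)ethan-1-one F2. Silylation with t-BuMe2SiOSO2CF3 and 2,6-lutidine would give 1-[2,4-bis(tert-butyldimethylsilyloxy)-6-heptylphenyl]ethan-1-one F3. Its lithium enolate (LiN(SiMe3)2, THF, −78 °C) would be acylated by imidazolide 8, made from acid 4 as in step 4, to benzyl 2,4-bis(benzyloxy)-6-{4-[2,4-bis(tert-butyldimethylsilyloxy)-6-heptylphenyl]-2,4-dioxobutyl}benzoate F4. n-Bu4NF buffered with AcOH would then release diketone 17, which closes to 18.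

3. Step 4. Proton transfer from the enolisable imidazolide to the enolate, or conjugate self-addition of the ynone enolate, may erode the Claisen condensation. The fallback sets out from acid 4 and comes back at 10; it forms the C4–alkyne bond last, with no ketone enolate involved. Acid 4 with Meldrum's acid, N,N'-dicyclohexylcarbodiimide and 4-(dimethylamino)pyridine would give the acyl Meldrum's acid benzyl 2,4-bis(benzyloxy)-6-[2-(2,2-dimethyl-4,6-dioxo-1,3-dioxan-5-ylidene)-2-hydroxyethyl]benzoate F5. Heating it with N,O-dimethylhydroxylamine (PhMe, 80 °C, acylketene trapping) would give the β-keto Weinreb amide benzyl 2,4-bis(benzyloxy)-6-{4-[methoxy(methyl)amino]-2,4-dioxobutyl}benzoate F6. Excess lithium non-1-yn-1-ide 6 (THF, −78 → 0 °C) would convert this amide into 10.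

**Further compounds**

F1 | step 7 | 2-{[(2S)-5-heptyl-2,7-dihydroxy-4-oxo-3,4-dihydro-2H-chromen-2-yl]methyl}-4,6-dihydroxybenzoic acid | CCCCCCCc1cc(O)cc2c1C(=O)C[C@](O)(Cc1cc(O)cc(O)c1C(=O)O)O2
F2 | step 6 | 1-(2,4-dihydroxy-6-heptylphenyl)ethan-1-one | CCCCCCCc1cc(O)cc(O)c1C(C)=O
F3 | step 6 | 1-[2,4-bis(tert-butyldimethylsilyloxy)-6-heptylphenyl]ethan-1-one | CCCCCCCc1cc(O[Si](C)(C)C(C)(C)C)cc(O[Si](C)(C)C(C)(C)C)c1C(C)=O
F4 | step 6 | benzyl 2,4-bis(benzyloxy)-6-{4-[2,4-bis(tert-butyldimethylsilyloxy)-6-heptylphenyl]-2,4-dioxobutyl}benzoate | CCCCCCCc1cc(O[Si](C)(C)C(C)(C)C)cc(O[Si](C)(C)C(C)(C)C)c1C(=O)CC(=O)Cc1cc(OCc2ccccc2)cc(OCc2ccccc2)c1C(=O)OCc1ccccc1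
F5 | step 4 | benzyl 2,4-bis(benzyloxy)-6-[2-(2,2-dimethyl-4,6-dioxo-1,3-dioxan-5-ylidene)-2-hydroxyethyl]benzoate | CC1(C)OC(=O)C(=C(O)Cc2cc(OCc3ccccc3)cc(OCc3ccccc3)c2C(=O)OCc2ccccc2)C(=O)O1
F6 | step 4 | benzyl 2,4-bis(benzyloxy)-6-{4-[methoxy(methyl)amino]-2,4-dioxobutyl}benzoate | CON(C)C(=O)CC(=O)Cc1cc(OCc2ccccc2)cc(OCc2ccccc2)c1C(=O)OCc1ccccc1
A1 | direct plan | 5-heptylresorcinol (5-heptylbenzene-1,3-diol) | CCCCCCCc1cc(O)cc(O)c1
A2 | direct plan | 1-[2,4-bis(benzyloxy)-6-heptylphenyl]ethan-1-one | CCCCCCCc1cc(OCc2ccccc2)cc(OCc2ccccc2)c1C(C)=O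
A3 | direct plan | benzyl 2,4-bis(benzyloxy)-6-methylbenzoate | Cc1cc(OCc2ccccc2)cc(OCc2ccccc2)c1C(=O)OCc1ccccc1
A4 | direct plan | [3,5-bis(benzyloxy)-2-(benzyloxycarbonyl)phenyl]acetic acid | OC(=O)Cc1cc(OCc2ccccc2)cc(OCc2ccccc2)c1C(=O)OCc1ccccc1
A5 | direct plan | benzyl 2,4-bis(benzyloxy)-6-{4-[2,4-bis(benzyloxy)-6-heptylphenyl]-2,4-dioxobutyl}benzoate | CCCCCCCc1cc(OCc2ccccc2)cc(OCc2ccccc2)c1C(=O)CC(=O)Cc1cc(OCc2ccccc2)cc(OCc2ccccc2)c1C(=O)OCc1ccccc1
A6 | direct plan | rac-2-[(5-heptyl-2,7-dihydroxy-4-oxo-3,4-dihydro-2H-chromen-2-yl)methyl]-4,6-dihydroxybenzoic acid | CCCCCCCc1cc(O)cc2c1C(=O)CC(O)(Cc1cc(O)cc(O)c1C(=O)O)O2
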